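## The problem

Labdane numbering is used throughout (ring A = C1–C5 and C10; ring B = C5–C10; C17 on C8; C18/C19 on C4; C20 on C10; chain C11–C16 on C9, with C16 the methyl on C13). The target 22 is a trans-fused decalin with five contiguous stereocentres around ring B (C5, C6, C8, C9, C10) and a sixth, C13, isolated in the chain. The quaternary C10 with its axial methyl is the anchor: once it is set, C5 (epimerisable beside a C6 carbonyl) goes to the trans fusion, and C9 and the two faces of ring B can be read from it. C13 lies four bonds from the nearest ring stereocentre and needs reagent control. C8 carries an equatorial hydroxyl and an axial methyl syn to C20, so the oxygen must come from α-face attack on a trigonal C8. The C6 oxygen is equatorial beside the C4 gem-dimethyl group, whereas hydride reagents would deliver the axial epimer. Three groups are fragile: the (Z)-2-methylbut-2-enoate (isomerises to the tiglate and is reducible), the tertiary allylic alcohol at C13 (ionises with acid and can form an 8,13-ether with the 8-hydroxyl) and the 6,8-dioxygenated ring B (retro-aldol or dehydration at the hydroxy-ketone stage). The enabling feature is that C6, at the ketone level, is flanked by C5=C10 and C7=C8, and both β-carbons, C10 and C8, are bonded to C9 in the target. β-Damascone is exactly this dienone with C1–C8 and C17–C20 in place, so a single carbon closes ring B. Because C9 must also bond to C11, that carbon should be nucleophilic three times over, which points to nitromethane.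

## Retrosynthesis

**Ester C6–O.** Target 22 is cut into triol 19 and angelic acid 20. The angelate is placed last because it would not survive the hydride, electron-transfer and alkaline peroxide steps that build ring B. The forward step must acylate one hindered secondary alcohol beside two tertiary ones without Z-to-E isomerisation.

**C6–H and C7–O.** Triol 19 comes from hydroxy ketone 18 by a thermodynamically controlled reduction, 18 from epoxy ketone 17 by cleavage of the C7–O bond, and 17 from enone 16. Hydration of a Δ7 alkene or hydride opening of a 7,8-epoxide was set aside, because regiochemistry there conflicts with trans-diaxial opening. In 17 the carbonyl dictates which C–O bond breaks. The forward steps need α-face epoxidation of 16 and an equatorial alcohol at C6.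

**C13.** The tertiary allylic alcohol of 16 is traced through allylic alcohol 15 and epoxy iodide 14 to epoxy alcohol 13, and 13 to the E-allylic alcohol 12 by asymmetric epoxidation. Vinyl addition to a C13 methyl ketone is shorter but gives no control at this remote centre. The chain is finished before C8 is oxygenated, so that no 8-hydroxyl is present to open the activated 13,14-epoxide. The C6 carbonyl of 16 is carried through 12–15 as a spectator allylic alcohol and re-oxidised afterwards.

**C7=C8 and C13=C14.** Diol 12 comes from dienone ester 11 by reduction of both carbonyl groups. Enone 11 comes from keto ester 9 through silyl enol ether 10, and 9 from diketone 7 and phosphonate 8 by olefination of the unhindered methyl ketone. The dehydrogenation is done here because the molecule then carries no hydroxyl and no terminal alkene. It also removes the C8 stereocentre, whose only task was to set C10.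

**C9–C11 and C9–N.** Diketone 7 comes from tertiary nitro compound 6 by radical denitration, and 6 from nitro ketone 4 and methyl vinyl ketone 5 by a nitro-Michael addition. The alternative, hydroxymethylation with formaldehyde followed by coupling of a C11 organometallic with a chiral epoxide, would need the C6 ketone masked and several protecting groups. Here the nitro group activates C9 once more, brings in C11, C12, C13 and C16 in one step, and then leaves.

**C8–C9 and C9–C10 (key step).** Nitro ketone 4 is opened at both bonds to C9, through the open-chain nitro ketone 3, to β-damascone 1 and nitromethane 2. The precursor has no ring B and no stereocentre. The forward reaction must add nitromethane enantioselectively at C8 and then force the nitronate onto the fully substituted C10.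

## Roads not taken

Alternative 1: Both rings are cut at once (C5–C10 and C8–C9) to the acyclic trienimide A2. Et2AlCl would promote the intramolecular Diels–Alder reaction of its (E)-β-methyl enimide with the tethered 2-silyloxydiene to give A1.
- Merits: the reaction class is known; the auxiliary sets C9 and C10 together; C11 arrives as an acyl carbon, so no nitro removal and no radical C–H step are needed; the silyl enol ether is regiodefined for the later enone.
- Weak points: A2 needs a long linear synthesis of a stereodefined trisubstituted enimide and a silyloxydiene beside a gem-dimethyl carbon. The dienophile is β,β-disubstituted and the diene terminus neighbours a quaternary carbon, so cycloaddition will be slow. Et2AlCl may desilylate the dienol ether or divert it into stepwise addition. The C8 methyl centre is again set only to be erased, and the auxiliary must be removed.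
- Comparison: A1 is reached by better-precedented chemistry and settles C9 more securely. The chosen plan sets against this a bicyclic core made in one operation from two commodity chemicals, with no auxiliary.

Alternative 2: Ring A is cut at C1–C10 and C4–C5. The diene A5 would add across a methyl-bearing double bond of quinone A4 under the triflimide-activated oxazaborolidinium catalyst from (R)-diphenylprolinol and o-tolylboronic acid, giving the cis-fused enedione A3.
- Merits: it is catalytic, enantioselective and one step from commercial materials, so it equals the chosen plan in directness. Its reaction class is well precedented. A3 already has the C6 carbonyl, the C7=C8 bond and the C8 methyl, so no dehydrogenation and no sacrificial stereocentre are needed.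
- Weak points: the terminus of A5 that must bond to C5 carries a cis methyl, so the diene reaches the s-cis form poorly and may polymerise under a cationic catalyst. A3 has a carbonyl at C9: the chain must be added to a ketone beside the quaternary C10 and the oxygen then removed with control of the C9 hydrogen. The two carbonyl groups must be told apart, the ring A alkene reduced and C5 epimerised.
- Comparison: in precedent this road is the stronger. The chosen plan sets against it a nitro group at C9 that is both a nucleophilic handle for the chain and traceless.

Alternative 3: Ring A is cut at C4–C5 with ring B already built. TiCl4 would ionise the tertiary chloride of A7, and C5 of its silyl dienol ether would attack the cation to give A6.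
- Merits: tertiary alkylation of silyl enol ethers is known. A6 is the Δ7-6-one with C11 oxygenated, the same hub as 11 or 16. C9 and C10 are fixed beforehand.
- Weak points: A7 is a cyclohexadiene with a quaternary C10 beside C9, so it needs its own enantioselective synthesis and the difficulty is moved rather than removed. The new bond joins C5 to a quaternary C4 next to a quaternary C10, where elimination of the cation and proto-desilylation compete. The C11 oxygen must still be turned into a carbon chain in the presence of the enone.
- Comparison: the key step is better precedented than that of the chosen plan. The chosen plan buys the C4–C5 bond ready-made in 1 and is far shorter to the bicycle.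

Key step: step 1

Assumption: the facial sense of cinchona thiourea catalysis known for chalcones is taken to hold for the crotonyl ketone of 1, which makes the quinidine-derived catalyst the one that gives (R)-3; if the sense is opposite, the quinine-derived pseudoenantiomer is used and nothing else changes.

## Route

Step 1
Reactants: 1 β-damascone; 2 nitromethane
Product: 4 9β-nitro-4,4,8α,10β-tetramethyl-trans-decalin-6-one in labdane numbering, via nitro ketone 3 (not isolated)
Conditions: MeNO2 (10 equiv), 9-amino-9-deoxy-epi-quinidine 3,5-(CF3)2C6H3-thiourea (10 mol %), toluene, 25 °C; evaporate; DBU (1.5 equiv), MeCN, 25→60 °C; AcOH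
Reagents that add atoms: none
Why: Proposed new method: the bifunctional thiourea binds the C6 carbonyl and ion-pairs the nitronate, which adds to the unhindered crotonyl β-carbon C8 (a known catalytic nitro-Michael addition to an acyclic enone) and sets C8 as R, while C10 is left alone because it is fully substituted and twisted out of conjugation. After nitromethane is stripped off, DBU regenerates the nitronate of 3, whose carbon C9 attacks C10 in a 6-endo-trig Michael closure of ring B; the closest known reaction type is the ring-closing second conjugate addition of the [5+1] annulation of divinyl ketones with nitromethane to 4-nitrocyclohexanones, which has not been shown for a tetrasubstituted β-carbon. The acyl group of 3 is already rotated out of the alkene plane, which holds C7 above the C5=C10 bond as the closure requires, and the equilibrium is pulled forward because 4 is drained as its more substituted nitronate. C10 is controlled by C8: in the chair-like transition state and in the product the C8 methyl is equatorial, which places C20 axial and C1 equatorial on ring B (1,3-relay). C9 and C5 are set by equilibration through the nitronate and the C6 enolate (equatorial nitro, trans fusion). The step needs regioselectivity for C8 in the first addition (secured by the hindered C10), C- over O-attack of the nitronate (secured by six-membered ring formation) and diastereoselectivity at C10. Because C8 is erased in step 5, the diastereomeric purity of 4 becomes the enantiomeric purity of all later compounds, so 4 is purified as a single diastereomer.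

Step 2
Reactants: 4 nitro ketone; 5 methyl vinyl ketone
Product: 6 9β-nitro-9α-(3-oxobutyl)-4,4,8α,10β-tetramethyl-trans-decalin-6-one
Conditions: 5 (2 equiv), tetramethylguanidine (0.2 equiv), MeCN, 0→25 °C
Reagents that add atoms: none
Why: Nitro-Michael addition of a secondary nitronate to an enone; the weak catalytic base deprotonates only the nitro compound, and the enone is expected to approach the axial α face of C9 away from C20, though the C9 configuration is immaterial because C9 becomes a radical in step 3.

Step 3
Reactants: 6 tertiary nitro diketone
Product: 7 9β-(3-oxobutyl)-4,4,8α,10β-tetramethyl-trans-decalin-6-one (9α-H)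
Conditions: Bu3SnH (3 equiv), AIBN (0.3 equiv), toluene, 110 °C
Reagents that add atoms: none
Why: Radical denitration of a tertiary nitro compound (Ono); the C9 radical should take hydrogen axially on the α face, anti to the axial C20 methyl, which puts the chain equatorial (9β) as in the target.

Step 4
Reactants: 7 diketone; 8 triethyl phosphonoacetate
Product: 9 ethyl (13E)-6-oxo-8βH-labd-13-en-15-oate
Conditions: 8, NaH, THF, 0→65 °C; chromatography to remove the 13Z isomer
Reagents that add atoms: none
Why: Horner–Wadsworth–Emmons olefination, chemoselective for the unhindered methyl ketone because the C6 ketone is flanked by C5 and the two quaternary carbons; the E isomer should predominate under the usual thermodynamic control and is separated from the minor Z isomer.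

Step 5
Reactants: 9 keto ester
Product: 11 ethyl (13E)-6-oxolabda-7,13-dien-15-oate, via trimethylsilyl enol ether 10 (not isolated)
Conditions: TMSOTf, Et3N, CH2Cl2, 0 °C; then Pd(OAc)2 (1.1 equiv), MeCN, 25 °C
Reagents that add atoms: trimethylsilyl triflate, C[Si](C)(C)OS(=O)(=O)C(F)(F)F (silyl group present only in intermediate 10)
Why: Saegusa–Ito dehydrogenation; soft enolisation goes toward C7 because a C5=C6 enol ether would be tetrasubstituted and strained against the C4 methyls, and the palladium enolate can reach the β face for syn elimination of the axial 8β-H, which removes the C8 stereocentre.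

Step 6
Reactants: 11 dienone ester
Product: 12 (13E)-labda-7,13-diene-6β,15-diol
Conditions: i-Bu2AlH (5 equiv), CH2Cl2, −78→0 °C; Rochelle salt
Reagents that add atoms: none
Why: Hydride reduction of the ester to the allylic alcohol and 1,2-reduction of the enone; hydride should enter C6 from the open α face to give the 6β-alcohol, whose configuration is immaterial because C6 is re-oxidised in step 10.

Step 7
Reactants: 12 diol
Product: 13 (13R,14R)-13,14-epoxylabd-7-ene-6β,15-diol
Conditions: Ti(Oi-Pr)4 (1.0 equiv), D-(−)-diisopropyl tartrate (1.2 equiv), t-BuOOH (1.5 equiv), 4 Å MS, CH2Cl2, −25 °C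
Reagents that add atoms: tert-butyl hydroperoxide, CC(C)(C)OO
Why: Sharpless asymmetric epoxidation; the D-(−)-tartrate gives the (2R,3R)-type epoxide of an E-3,3-disubstituted allylic alcohol, hence 13R,14R under reagent control, and the primary allylic alcohol reacts far faster than the hindered cyclic secondary one.

Step 8
Reactants: 13 epoxy diol
Product: 14 (13R,14S)-13,14-epoxy-15-iodolabd-7-en-6β-ol
Conditions: PPh3, I2, imidazole, THF, 0 °C
Reagents that add atoms: iodine, II
Why: Garegg–Samuelsson (Appel-type) iodination, selective for the primary alcohol because the axial 6β-hydroxyl between C5 and two syn-axial methyls cannot form the alkoxyphosphonium ion at a useful rate; the 14S descriptor reflects only the change in substituent priority.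

Step 9
Reactants: 14 epoxy iodide
Product: 15 (13R)-labda-7,14-diene-6β,13-diol
Conditions: Zn dust, AcOH (1.5 equiv), MeOH, 0→25 °C
Reagents that add atoms: none
Why: Reductive ring opening of a 2,3-epoxy iodide: zinc inserts into the C15–I bond and the epoxide oxygen leaves from C14, giving the C14=C15 vinyl group and the tertiary alcohol with the C13–O bond, and so the 13R configuration, untouched.

Step 10
Reactants: 15 diol
Product: 16 (13R)-13-hydroxylabda-7,14-dien-6-one
Conditions: Dess–Martin periodinane, NaHCO3, CH2Cl2, 0→25 °C
Reagents that add atoms: none
Why: Dess–Martin oxidation of the secondary allylic alcohol back to the enone; the tertiary alcohol cannot be oxidised and the buffered medium spares it from ionisation.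

Step 11
Reactants: 16 enone
Product: 17 (13R)-7α,8α-epoxy-13-hydroxylabd-14-en-6-one
Conditions: 30 % H2O2, NaOH, MeOH, 0→25 °C
Reagents that add atoms: hydrogen peroxide, OO
Why: Weitz–Scheffer nucleophilic epoxidation, specific for the enone; hydroperoxide adds to C8 from the α face because the β face is blocked by the syn-axial C20 methyl, which sets the C8–O bond α and the C17 methyl β.

Step 12
Reactants: 17 epoxy ketone
Product: 18 (13R)-8α,13-dihydroxylabd-14-en-6-one
Conditions: SmI2 (2.5 equiv), THF/MeOH, −90→−78 °C
Reagents that add atoms: none
Why: Reductive opening of an α,β-epoxy ketone by SmI2 (Molander): the ketyl expels the α oxygen, so only the C7–O bond breaks and the C8 configuration is kept.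

Step 13
Reactants: 18 hydroxy ketone
Product: 19 (13R)-labd-14-ene-6α,8α,13-triol (6α-hydroxysclareol)
Conditions: Li, NH3(l), THF, t-BuOH, −78 °C; NH4Cl
Reagents that add atoms: none
Why: Dissolving-metal reduction of a hindered cyclohexanone, which gives the more stable equatorial alcohol; 6α is favoured because a 6β-hydroxyl would be syn-axial to both C20 and the 4β-methyl, and the isolated vinyl group and the alkoxides are expected to be inert at −78 °C.

Step 14
Reactants: 19 triol; 20 angelic acid
Product: 22 6α-angeloyloxy-(13R)-labd-14-ene-8α,13-diol, via mixed anhydride 21 (not isolated)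
Conditions: 20 (3 equiv), 2,4,6-trichlorobenzoyl chloride, Et3N, toluene, 25 °C; then 19, 80 °C
Reagents that add atoms: 2,4,6-trichlorobenzoyl chloride, O=C(Cl)c1c(Cl)cc(Cl)cc1Cl (aroyl group present only in intermediate 21)
Why: Yamaguchi-type mixed-anhydride esterification run without a nucleophilic catalyst, the established way to make angelates without Z-to-E isomerisation; only the secondary 6α-hydroxyl is acylated because the other two are tertiary.

## Compound list

1 | β-damascone, (E)-1-(2,6,6-trimethylcyclohex-1-en-1-yl)but-2-en-1-one | C/C=C/C(=O)C1=C(C)CCCC1(C)C | starting material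
2 | nitromethane | C[N+](=O)[O-] | starting material
3 | (R)-3-methyl-4-nitro-1-(2,6,6-trimethylcyclohex-1-en-1-yl)butan-1-one | O=C(C[C@H](C[N+](=O)[O-])C)C1=C(C)CCCC1(C)C | intermediate
4 | 9β-nitro-4,4,8α,10β-tetramethyl-trans-decalin-6-one (5α-H, 9α-H) | [O-][N+](=O)[C@@H]1[C@@]2(C)CCCC(C)(C)[C@@H]2C(=O)C[C@H]1C | intermediate
5 | methyl vinyl ketone | C=CC(C)=O | starting material
6 | 9β-nitro-9α-(3-oxobutyl)-4,4,8α,10β-tetramethyl-trans-decalin-6-one (expected C9 epimer) | CC(=O)CC[C@@]1([N+](=O)[O-])[C@@]2(C)CCCC(C)(C)[C@@H]2C(=O)C[C@H]1C | intermediate
7 | 9β-(3-oxobutyl)-4,4,8α,10β-tetramethyl-trans-decalin-6-one (9α-H) | CC(=O)CC[C@@H]1[C@@]2(C)CCCC(C)(C)[C@@H]2C(=O)C[C@H]1C | intermediate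
8 | triethyl phosphonoacetate | CCOC(=O)CP(=O)(OCC)OCC | starting material
9 | ethyl (13E)-6-oxo-8βH-labd-13-en-15-oate (C17 α) | CCOC(=O)/C=C(\C)CC[C@@H]1[C@@]2(C)CCCC(C)(C)[C@@H]2C(=O)C[C@H]1C | intermediate
10 | ethyl (13E)-6-(trimethylsilyloxy)-8βH-labda-6,13-dien-15-oate | CCOC(=O)/C=C(\C)CC[C@@H]1[C@@]2(C)CCCC(C)(C)[C@@H]2C(O[Si](C)(C)C)=C[C@H]1C | intermediate
11 | ethyl (13E)-6-oxolabda-7,13-dien-15-oate | CCOC(=O)/C=C(\C)CC[C@@H]1[C@@]2(C)CCCC(C)(C)[C@@H]2C(=O)C=C1C | intermediate
12 | (13E)-labda-7,13-diene-6β,15-diol (expected C6 epimer) | OC/C=C(\C)CC[C@@H]1[C@@]2(C)CCCC(C)(C)[C@@H]2[C@H](O)C=C1C | intermediate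
13 | (13R,14R)-13,14-epoxylabd-7-ene-6β,15-diol | OC[C@H]1O[C@]1(C)CC[C@@H]2[C@@]3(C)CCCC(C)(C)[C@@H]3[C@H](O)C=C2C | intermediate
14 | (13R,14S)-13,14-epoxy-15-iodolabd-7-en-6β-ol | IC[C@H]1O[C@]1(C)CC[C@@H]2[C@@]3(C)CCCC(C)(C)[C@@H]3[C@H](O)C=C2C | intermediate
15 | (13R)-labda-7,14-diene-6β,13-diol | C=C[C@](C)(O)CC[C@@H]1[C@@]2(C)CCCC(C)(C)[C@@H]2[C@H](O)C=C1C | intermediate
16 | (13R)-13-hydroxylabda-7,14-dien-6-one | C=C[C@](C)(O)CC[C@@H]1[C@@]2(C)CCCC(C)(C)[C@@H]2C(=O)C=C1C | intermediate
17 | (13R)-7α,8α-epoxy-13-hydroxylabd-14-en-6-one | C=C[C@](C)(O)CC[C@@H]1[C@@]2(C)CCCC(C)(C)[C@@H]2C(=O)[C@H]3O[C@@]13C | intermediate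
18 | (13R)-8α,13-dihydroxylabd-14-en-6-one | C=C[C@](C)(O)CC[C@@H]1[C@@]2(C)CCCC(C)(C)[C@@H]2C(=O)C[C@@]1(C)O | intermediate
19 | (13R)-labd-14-ene-6α,8α,13-triol | C=C[C@](C)(O)CC[C@@H]1[C@@]2(C)CCCC(C)(C)[C@@H]2[C@@H](O)C[C@@]1(C)O | intermediate
20 | angelic acid, (Z)-2-methylbut-2-enoic acid | C/C=C(/C)C(=O)O | starting material
21 | angelic 2,4,6-trichlorobenzoic anhydride | C/C=C(/C)C(=O)OC(=O)c1c(Cl)cc(Cl)cc1Cl | intermediate
22 | 6α-angeloyloxy-(13R)-labd-14-ene-8α,13-diol (CNP0203829.1) | C=C[C@](C)(O)CC[C@@H]1[C@@]2(C)CCCC(C)(C)[C@@H]2[C@@H](OC(=O)/C(C)=C\C)C[C@@]1(C)O | target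

## Step count and least certain steps

Total: 14 steps. Longest linear sequence: 14 steps from 1.

**Step 1 (key step, proposed new method).** The ring closure may not occur: the nitronate may fail to add to the twisted, fully substituted C10, and the adduct may instead lose nitromethane by retro-addition or have its ring alkene moved out of conjugation. The first addition may also be slow or poorly enantioselective at the hindered ketone. Fallback with known reaction types, setting out from 1 and coming back at 7:
- Rh(acac)(C2H4)2 with the BINAP antipode that gives the 8R adduct catalyses conjugate addition of (E)-3-(trimethylsilyl)prop-1-enylboronic acid pinacol ester to 1 (Hayashi–Miyaura), giving (3R,4E)-3-methyl-6-(trimethylsilyl)-1-(2,6,6-trimethylcyclohex-1-en-1-yl)hex-4-en-1-one F1.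
- TiCl4 in CH2Cl2 at −78 °C closes ring B by intramolecular Hosomi–Sakurai addition, in which Lewis-acid activation makes C10 a tertiary cation equivalent. After base equilibration of C5 this gives 9β-vinyl-4,4,8α,10β-tetramethyl-trans-decalin-6-one F2.
- Cross-metathesis of F2 with 5, using the second-generation Grubbs catalyst RuCl2(PCy3)(H2IMes)(=CHPh), gives 9β-[(E)-3-oxobut-1-enyl]-4,4,8α,10β-tetramethyl-trans-decalin-6-one F3.
- H2 over Pd/C returns 7.

**Step 2.** Carbon–carbon bond formation at the neopentyl-type nitronate carbon may be slow, and the base may open ring B by retro-Michael cleavage once C9 is fully substituted. Fallback with a smaller electrophile, setting out from 4 and coming back at 7: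
- Henry reaction of 4 with aqueous formaldehyde and Et3N gives 9α-(hydroxymethyl)-9β-nitro-4,4,8α,10β-tetramethyl-trans-decalin-6-one F4.
- Bu3SnH/AIBN gives 9β-(hydroxymethyl)-4,4,8α,10β-tetramethyl-trans-decalin-6-one F5.
- Dess–Martin oxidation gives 6-oxo-4,4,8α,10β-tetramethyl-trans-decalin-9β-carbaldehyde F6, in which C9 can be equilibrated to the equatorial aldehyde if the radical step was unselective.
- Wittig reaction with 1-(triphenylphosphoranylidene)propan-2-one gives the enone F3 already described, and hydrogenation over Pd/C returns 7.

**Step 11.** Alkaline peroxide may deprotonate C9 (γ to the enone), which would epimerise C9 or move the double bond, and the facial selectivity at C8 may be incomplete. Fallback that avoids the epoxide, setting out from 16 and coming back at 18: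
- Copper-catalysed conjugate borylation (CuCl, NaOt-Bu, DPEphos, B2pin2, MeOH, THF) from the α face gives (13R)-13-hydroxy-8α-(4,4,5,5-tetramethyl-1,3,2-dioxaborolan-2-yl)labd-14-en-6-one F7.
- Oxidation with NaBO3·4H2O, with retention at C8, gives 18.

**Step 13.** The lithium alkoxide of the β-hydroxy ketone may undergo retro-aldol opening of ring B, the allylic C13–O bond may be cleaved, or selectivity for the equatorial alcohol may be incomplete. Fallback that separates reduction from stereocontrol, setting out from 18 and coming back at 19:
- NaBH4 in MeOH gives (13R)-labd-14-ene-6β,8α,13-triol F8 by α-face hydride attack.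
- Meerwein–Ponndorf–Verley/Oppenauer equilibration (Al(Oi-Pr)3, i-PrOH, trace acetone, reflux) should funnel the axial alcohol to the equatorial 19.

**Step 14.** The angeloyl group may isomerise to tigloyl during activation, and acylation of the hindered 6α-hydroxyl may be slow. Fallback that builds the Z alkene on the ester, setting out from 19 and coming back at 22:
- Acylation with 2-[bis(2,2,2-trifluoroethoxy)phosphoryl]propanoic acid (DCC, DMAP) gives the 6α-O-[2-(bis(2,2,2-trifluoroethoxy)phosphoryl)propanoyl] ester of 19, F9.
- Still–Gennari olefination with acetaldehyde (KN(SiMe3)2, 18-crown-6, THF, −78 °C) gives the Z-configured ester 22.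

## Further compounds

F1 | step 1 | (3R,4E)-3-methyl-6-(trimethylsilyl)-1-(2,6,6-trimethylcyclohex-1-en-1-yl)hex-4-en-1-one | O=C(C[C@H](/C=C/C[Si](C)(C)C)C)C1=C(C)CCCC1(C)C
F2 | step 1 | 9β-vinyl-4,4,8α,10β-tetramethyl-trans-decalin-6-one | C=C[C@@H]1[C@@]2(C)CCCC(C)(C)[C@@H]2C(=O)C[C@H]1C
F3 | step 1 | 9β-[(E)-3-oxobut-1-enyl]-4,4,8α,10β-tetramethyl-trans-decalin-6-one | CC(=O)/C=C/[C@@H]1[C@@]2(C)CCCC(C)(C)[C@@H]2C(=O)C[C@H]1C
F4 | step 2 | 9α-(hydroxymethyl)-9β-nitro-4,4,8α,10β-tetramethyl-trans-decalin-6-one | OC[C@@]1([N+](=O)[O-])[C@@]2(C)CCCC(C)(C)[C@@H]2C(=O)C[C@H]1C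
F5 | step 2 | 9β-(hydroxymethyl)-4,4,8α,10β-tetramethyl-trans-decalin-6-one | OC[C@@H]1[C@@]2(C)CCCC(C)(C)[C@@H]2C(=O)C[C@H]1C
F6 | step 2 | 6-oxo-4,4,8α,10β-tetramethyl-trans-decalin-9β-carbaldehyde | O=C[C@@H]1[C@@]2(C)CCCC(C)(C)[C@@H]2C(=O)C[C@H]1C
F7 | step 11 | (13R)-13-hydroxy-8α-(4,4,5,5-tetramethyl-1,3,2-dioxaborolan-2-yl)labd-14-en-6-one | C=C[C@](C)(O)CC[C@@H]1[C@@]2(C)CCCC(C)(C)[C@@H]2C(=O)C[C@@]1(C)B3OC(C)(C)C(C)(C)O3
F8 | step 13 | (13R)-labd-14-ene-6β,8α,13-triol | C=C[C@](C)(O)CC[C@@H]1[C@@]2(C)CCCC(C)(C)[C@@H]2[C@H](O)C[C@@]1(C)O
F9 | step 14 | 6α-O-[2-(bis(2,2,2-trifluoroethoxy)phosphoryl)propanoyl]-(13R)-labd-14-ene-6α,8α,13-triol | C=C[C@](C)(O)CC[C@@H]1[C@@]2(C)CCCC(C)(C)[C@@H]2[C@@H](OC(=O)C(C)P(=O)(OCC(F)(F)F)OCC(F)(F)F)C[C@@]1(C)O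
A1 | alternative 1 | trans-fused 6-(triisopropylsilyloxy)drim-6-en-11-oyl 4-benzyloxazolidin-2-one imide (8β-methyl, 9β-acyl) | O=C1OC[C@H](Cc2ccccc2)N1C(=O)[C@@H]1[C@@]2(C)CCCC(C)(C)[C@@H]2C(O[Si](C(C)C)(C(C)C)C(C)C)=C[C@@H]1C
A2 | alternative 1 | N-[(2E,10E)-3,7,7-trimethyl-9-(triisopropylsilyloxy)dodeca-2,8,10-trienoyl]-4-benzyloxazolidin-2-one | O=C1OC[C@H](Cc2ccccc2)N1C(=O)/C=C(\C)CCCC(C)(C)C=C(O[Si](C(C)C)(C(C)C)C(C)C)/C=C/C
A3 | alternative 2 | cis-2,5,5,8a-tetramethyl-4a,5,8,8a-tetrahydronaphthalene-1,4-dione | O=C1C(C)=CC(=O)[C@@H]2C(C)(C)C=CC[C@@]21C
A4 | alternative 2 | 2,6-dimethyl-1,4-benzoquinone | CC1=CC(=O)C=C(C)C1=O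
A5 | alternative 2 | 4-methylpenta-1,3-diene | CC(C)=CC=C
A6 | alternative 3 | 11-(tert-butyldimethylsilyloxy)drim-7-en-6-one | CC(C)(C)[Si](C)(C)OC[C@@H]1[C@@]2(C)CCCC(C)(C)[C@@H]2C(=O)C=C1C
A7 | alternative 3 | 5-(tert-butyldimethylsilyloxymethyl)-6-(4-chloro-4-methylpentyl)-4,6-dimethyl-2-(trimethylsilyloxy)cyclohexa-1,3-diene | CC(C)(C)[Si](C)(C)OC[C@@H]1[C@@](C)(CCCC(C)(C)Cl)C=C(O[Si](C)(C)C)C=C1C
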